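**Retrosynthetic overview**
1. Endgame: C16=C17 is unmasked from a Mannich base, C9 is oxidised and O7/O11 are acetylated. The ten-membered ring is closed at C7–C8 by Nozaki–Hiyama–Kishi addition of the C8 iodide of a ring D 2-iodoenone to the C7 aldehyde.
2. Ring D comes in whole: Mukaiyama–Michael addition of the C11 methyl ketone (C12 as nucleophile) to (S)-4-silyloxycyclopent-2-enone forms C12–C13 and sets C13. The resulting silyl enol ether is aminomethylated at C16.
3. The two arms on ring A (C5–C6–C7=O and C10–C9(O)–C11(=O)–C12H3) are released by ozonolysis of a temporary cyclohexene ring (C5–C6–C7=C11–C9–C10). This is the ring of (S)-carvone, whose methyl group is C12.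
4. Ring A (C1–C5, C10) is closed at C3–C4 by an iron-hydride radical cyclisation. The enabling feature is the carvone isopropenyl group on C5 (C4 with C18/C19), a 1,1-disubstituted alkene that gives the tertiary C4 radical and hence the gem-dimethyl carbon. It stands trans and vicinal to quaternary C10, which carries a three-carbon arm ending in a C3 tosylhydrazone whose nitrogen leaves as N2.
5. Ring order: carvone ring (bought, temporary) → ring A (key step) → carvone ring opened → ring D attached (bought) → ten-membered ring.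

Key step: step 5

Remark: locants follow the 8,9-seco-ent-kaurane skeleton (ring A C1–C5/C10, C18/C19 on C4, C20 on C10; ten-membered ring C5–C6–C7–C8–C14–C13–C12–C11–C9–C10; ring D C8, C14, C13, C16, C15; C17 exocyclic); the target is 5R,7R,10R,11S,13R, and (S)-4-(tert-butyldimethylsilyloxy)cyclopent-2-enone is taken as purchasable.

**Route**

Step 1
Reactants: 1 (S)-(+)-carvone
Product: 2 (5S,6R)-2,6-dimethyl-5-(prop-1-en-2-yl)cyclohex-2-en-1-one (trans-6-methylcarvone; its C6 epimer is carried along)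
Conditions: LiN(iPr)2, THF, −78 °C; MeI, −78 → 0 °C
Reagents that add atoms: iodomethane, IC
Why: Kinetic α′-deprotonation and enolate methylation; the C6 (= C10) configuration is irrelevant because the centre is enolised again in step 2.

Step 2
Reactants: 2 6-methylcarvone
Product: 3 (5R,6R)-2,6-dimethyl-5-(prop-1-en-2-yl)-6-(prop-2-yn-1-yl)cyclohex-2-en-1-one
Conditions: LiN(iPr)2, THF/DMPU, −78 °C; propargyl bromide, −78 → 0 °C
Reagents that add atoms: propargyl bromide, C#CCBr
Why: Enolate alkylation; the electrophile should enter anti to the neighbouring isopropenyl group, which sets quaternary C10 with the C1 arm trans and the methyl cis to the isopropenyl group.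

Step 3
Reactants: 3 propargyl ketone
Product: 4 3-[(1R,6R)-1,3-dimethyl-2-oxo-6-(prop-1-en-2-yl)cyclohex-3-en-1-yl]propanal
Conditions: [CpRu(MeCN)3]PF6 (cat.), 5,5′-bis(trifluoromethyl)-2,2′-bipyridine (cat.), acetone/H2O, 25 °C
Reagents that add atoms: water, O
Why: Ruthenium-vinylidene anti-Markovnikov hydration of the terminal alkyne should give the C3 aldehyde only; the alkenes and the enone are not substrates.

Step 4
Reactants: 4 keto aldehyde
Product: 5 (E)-N′-tosylhydrazone of 4 at C3
Conditions: TsNHNH2, MeOH, 25 °C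
Reagents that add atoms: p-toluenesulfonyl hydrazide, Cc1ccc(cc1)S(=O)(=O)NN
Why: Hydrazone condensation; the aldehyde should react far faster than the hindered conjugated ketone.

Step 5
Reactants: 5 tosylhydrazone
Product: 7 (4aR,8aR)-2,5,5,8a-tetramethyl-4a,5,6,7,8,8a-hexahydronaphthalen-1(4H)-one, via cyclised tosylhydrazide 6 (not isolated)
Conditions: Fe(acac)3 (cat.), PhSiH3, EtOH, 60 °C; then Et3N, 80 °C
Reagents that add atoms: none
Why: A trivalent iron hydride formed from Fe(acac)3 and PhSiH3 transfers H• to C18 of the isopropenyl group, the tertiary C4 radical adds to the hydrazone carbon C3, and the hydrazinyl radical is reduced and protonated to hydrazide 6; Et3N then expels sulfinate and the monoalkyl diazene loses N2, leaving C3 as CH2. The closest known reaction type is the iron-hydride (MHAT) reductive alkylation of unactivated alkenes with tosylhydrazones, together with radical cyclisation onto C=N acceptors. Ring A closes in the 6-exo-trig mode (C=N exocyclic) through a chair transition state. No lasting stereocentre is created: C4 becomes the gem-dimethyl carbon, C3 ends as CH2, and the trans ring fusion (5R,10R) is already fixed by the trans, diequatorial C5 and C10 substituents. Hydrogen-atom transfer must go to the electron-rich 1,1-disubstituted alkene and not to the enone, which the polarity preference of MHAT should secure. Cyclisation must outrun reduction of the radical, which the quaternary C10 in the tether and the radicophilic sulfonylhydrazone favour, and the ring enone is out of reach of the C4 radical (only 4-exo or 5-endo paths).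

Step 6
Reactants: 7 decalin enone
Product: 8 (1R,4aR,8aR)-2,5,5,8a-tetramethyl-1,4,4a,5,6,7,8,8a-octahydronaphthalen-1-ol (C9 hydroxyl cis to the C10 methyl)
Conditions: NaBH4, CeCl3·7H2O, MeOH, −40 → 0 °C
Reagents that add atoms: none
Why: Luche 1,2-reduction; hydride should attack anti to the axial C10 methyl, giving the equatorial C9 alcohol as a temporary stereocentre that later steers C11.

Step 7
Reactants: 8 allylic alcohol
Product: 9 tert-butyldimethylsilyl ether of 8
Conditions: TBSOTf, 2,6-lutidine, CH2Cl2, 0 °C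
Reagents that add atoms: tert-butyldimethylsilyl triflate, CC(C)(C)[Si](C)(C)OS(=O)(=O)C(F)(F)F
Why: Silylation of the hindered secondary alcohol with the silyl triflate; the bulky non-chelating ether is wanted for step 12.

Step 8
Reactants: 9 silyl ether
Product: 11 (3S)-3-(tert-butyldimethylsilyloxy)-3-[(1R,2R)-2-(2,2-dimethoxyethyl)-1,3,3-trimethylcyclohexyl]propan-2-one, via keto aldehyde 10 (not isolated)
Conditions: O3, CH2Cl2/MeOH, −78 °C; Me2S, → 25 °C; then HC(OMe)3, PPTS, 25 °C
Reagents that add atoms: ozone, [O-][O+]=O; trimethyl orthoformate, COC(OC)OC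
Why: Ozonolysis of the only C=C opens the temporary ring to the C11 methyl ketone and the C7 aldehyde, and acid-catalysed acetalisation should take the aldehyde and leave the hindered α-silyloxy ketone.

Step 9
Reactants: 11 keto acetal
Product: 12 trimethylsilyl enol ether of 11 (C11(OSiMe3)=C12H2)
Conditions: LiN(iPr)2, Me3SiCl, THF, −78 °C
Reagents that add atoms: chlorotrimethylsilane, C[Si](C)(C)Cl
Why: Kinetic enolisation and O-silylation at the methyl group C12; the other α-hydrogen (C9–H) is tertiary and shielded by quaternary C10 and the silyl ether.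

Step 10
Reactants: 12 silyl enol ether; 13 (S)-4-(tert-butyldimethylsilyloxy)cyclopent-2-en-1-one
Product: 15 Mannich base (ring D cyclopentanone with C16–CH2NMe2 and C14–OTBS; C13 joined to C12), via Michael adduct silyl enol ether 14 (not isolated)
Conditions: TASF (cat.), THF, −78 → −40 °C; then CH2=NMe2+ I−, CH2Cl2, −40 → 0 °C; NaHCO3 work-up
Reagents that add atoms: N,N-dimethylmethyleneiminium iodide (Eschenmoser's salt), C=[N+](C)C.[I-]
Why: Fluoride-catalysed Mukaiyama–Michael addition, which leaves the acetal alone, should occur anti to the C14 silyloxy group and so set C13 (R in the target); the regiodefined silyl enol ether is then aminomethylated at C16 (Mannich reaction, trans to the C13 chain).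

Step 11
Reactants: 15 Mannich base
Product: 16 cyclopent-2-enone (C8=C14) carrying the C16 aminomethyl group and the C13 side chain
Conditions: DBU, CH2Cl2, 0 °C
Reagents that add atoms: none
Why: E1cB loss of silanol from the β-silyloxy ketone gives the conjugated ring D enone; the shielded C9–H and the poorer amine leaving group should not compete at this temperature.

Step 12
Reactants: 16 enone ketone
Product: 17 (11S)-alcohol of 16 (9,11-syn)
Conditions: NaBH4, MeOH/CH2Cl2 (1:1), −78 °C
Reagents that add atoms: none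
Why: Low-temperature borohydride reduction should take the saturated α-silyloxy ketone before the conjugated enone; polar Felkin–Anh addition next to the non-chelating C9 silyl ether should give the syn product, which is 11S.

Step 13
Reactants: 17 enone alcohol
Product: 18 2-iodo enone (iodine on C8)
Conditions: I2, pyridine, CH2Cl2, 0 → 25 °C
Reagents that add atoms: iodine, [I][I]
Why: α-Iodination of the enone by pyridine conjugate addition, iodination of the enolate and elimination places iodine on C8 only.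

Step 14
Reactants: 18 iodo enone acetal
Product: 19 C7 aldehyde of 18
Conditions: TsOH·H2O (2 equiv), acetone/H2O, 25 °C; NaHCO3 work-up
Reagents that add atoms: water, O
Why: Acid hydrolysis of the dimethyl acetal; the amine is protonated and the hindered secondary silyl ether should survive.

Step 15
Reactants: 19 iodo enone aldehyde
Product: 20 macrocyclic diol (7R,11S; ten-membered ring closed at C7–C8, C9–OTBS, C16–CH2NMe2)
Conditions: CrCl2, NiCl2 (cat.), chiral oxazoline–sulfonamide ligand, Et3N, THF, 25 °C, 2 mM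
Reagents that add atoms: none
Why: Nozaki–Hiyama–Kishi reaction: zerovalent nickel inserts into C8–I, transmetalation gives a trivalent alkenylchromium that adds to the aldehyde only, and the C7 configuration is put under reagent control by the ligand antipode that delivers 7R.

Step 16
Reactants: 20 diol
Product: 21 7,11-diacetate
Conditions: Ac2O, DMAP, pyridine, CH2Cl2, 0 → 25 °C
Reagents that add atoms: acetic anhydride, CC(=O)OC(C)=O
Why: Acylation of the two free secondary alcohols; O9 is still silylated.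

Step 17
Reactants: 21 diacetate
Product: 22 C9 alcohol
Conditions: HF·pyridine, THF, 0 → 40 °C
Reagents that add atoms: none
Why: Acidic fluoride desilylation, under which the acetates should neither cleave nor migrate.

Step 18
Reactants: 22 alcohol
Product: 23 C9 ketone (dimethylamine adduct of the target)
Conditions: Dess–Martin periodinane, NaHCO3, CH2Cl2, 0 → 25 °C
Reagents that add atoms: none
Why: Buffered Dess–Martin oxidation of the neopentylic alcohol gives the α-acetoxy ketone without epimerising C11.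

Step 19
Reactants: 23 Mannich base
Product: 25 target CNP0417044.1, via methiodide 24 (not isolated)
Conditions: MeI, CH2Cl2, 25 °C; then NaHCO3 (aq), EtOAc, 25 °C
Reagents that add atoms: none
Why: N-Quaternisation and mild E1cB (Hofmann-type) elimination of the Mannich base should unveil the C16=C17 methylene last, with the base too weak to disturb the β- and α-acetoxy ketone units.

**Compound list**
1 | (S)-(+)-carvone, (5S)-2-methyl-5-(prop-1-en-2-yl)cyclohex-2-en-1-one | CC1=CC[C@H](C(C)=C)CC1=O | starting material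
2 | (5S,6R)-2,6-dimethyl-5-(prop-1-en-2-yl)cyclohex-2-en-1-one (with its C6 epimer) | CC1=CC[C@H](C(C)=C)[C@@H](C)C1=O | intermediate
3 | (5R,6R)-2,6-dimethyl-5-(prop-1-en-2-yl)-6-(prop-2-yn-1-yl)cyclohex-2-en-1-one | CC1=CC[C@H](C(C)=C)[C@@](C)(CC#C)C1=O | intermediate
4 | 3-[(1R,6R)-1,3-dimethyl-2-oxo-6-(prop-1-en-2-yl)cyclohex-3-en-1-yl]propanal | CC1=CC[C@H](C(C)=C)[C@@](C)(CCC=O)C1=O | intermediate
5 | (E)-N′-tosylhydrazone of 4 | CC1=CC[C@H](C(C)=C)[C@@](C)(CC/C=N/NS(=O)(=O)c2ccc(C)cc2)C1=O | intermediate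
6 | 4-methyl-N′-[(4aR,8aR)-1,1,4a,6-tetramethyl-5-oxo-1,2,3,4,4a,5,8,8a-octahydronaphthalen-2-yl]benzenesulfonohydrazide (both C3 epimers) | CC1=CC[C@@H]2C(C)(C)C(NNS(=O)(=O)c3ccc(C)cc3)CC[C@@]2(C)C1=O | intermediate
7 | (4aR,8aR)-2,5,5,8a-tetramethyl-4a,5,6,7,8,8a-hexahydronaphthalen-1(4H)-one | CC1=CC[C@@H]2C(C)(C)CCC[C@@]2(C)C1=O | intermediate
8 | (1R,4aR,8aR)-2,5,5,8a-tetramethyl-1,4,4a,5,6,7,8,8a-octahydronaphthalen-1-ol | CC1=CC[C@@H]2C(C)(C)CCC[C@@]2(C)[C@@H]1O | intermediate
9 | tert-butyldimethylsilyl ether of 8 | CC1=CC[C@@H]2C(C)(C)CCC[C@@]2(C)[C@@H]1O[Si](C)(C)C(C)(C)C | intermediate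
10 | 2-[(1R,2R)-2-[(1S)-1-(tert-butyldimethylsilyloxy)-2-oxopropyl]-2,6,6-trimethylcyclohexyl]acetaldehyde | CC(=O)[C@@H](O[Si](C)(C)C(C)(C)C)[C@]1(C)CCCC(C)(C)[C@H]1CC=O | intermediate
11 | (3S)-3-(tert-butyldimethylsilyloxy)-3-[(1R,2R)-2-(2,2-dimethoxyethyl)-1,3,3-trimethylcyclohexyl]propan-2-one | CC(=O)[C@@H](O[Si](C)(C)C(C)(C)C)[C@]1(C)CCCC(C)(C)[C@H]1CC(OC)OC | intermediate
12 | trimethylsilyl enol ether of 11 (C11(OSiMe3)=C12H2) | C=C(O[Si](C)(C)C)[C@@H](O[Si](C)(C)C(C)(C)C)[C@]1(C)CCCC(C)(C)[C@H]1CC(OC)OC | intermediate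
13 | (S)-4-(tert-butyldimethylsilyloxy)cyclopent-2-en-1-one | O=C1C=C[C@@H](O[Si](C)(C)C(C)(C)C)C1 | starting material
14 | Michael adduct as its C15 trimethylsilyl enol ether (C13 chain trans to C14–OTBS) | C[Si](C)(C)OC1=C[C@H](CC(=O)[C@@H](O[Si](C)(C)C(C)(C)C)[C@]2(C)CCCC(C)(C)[C@H]2CC(OC)OC)[C@@H](O[Si](C)(C)C(C)(C)C)C1 | intermediate
15 | Mannich base: 2-[(dimethylamino)methyl]-4-silyloxycyclopentanone with the C13 chain at position 3, all trans | O=C1[C@@H](CN(C)C)[C@H](CC(=O)[C@@H](O[Si](C)(C)C(C)(C)C)[C@]2(C)CCCC(C)(C)[C@H]2CC(OC)OC)[C@@H](O[Si](C)(C)C(C)(C)C)C1 | intermediate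
16 | ring D cyclopent-2-enone (C8=C14) with trans C16–CH2NMe2 and C13 chain; C11 ketone | O=C1C=C[C@@H](CC(=O)[C@@H](O[Si](C)(C)C(C)(C)C)[C@]2(C)CCCC(C)(C)[C@H]2CC(OC)OC)[C@@H]1CN(C)C | intermediate
17 | (11S)-alcohol of 16 (9S,11S, syn) | O=C1C=C[C@@H](C[C@H](O)[C@@H](O[Si](C)(C)C(C)(C)C)[C@]2(C)CCCC(C)(C)[C@H]2CC(OC)OC)[C@@H]1CN(C)C | intermediate
18 | 2-iodo enone of 17 (iodine on C8) | O=C1C(I)=C[C@@H](C[C@H](O)[C@@H](O[Si](C)(C)C(C)(C)C)[C@]2(C)CCCC(C)(C)[C@H]2CC(OC)OC)[C@@H]1CN(C)C | intermediate
19 | C7 aldehyde of 18 | O=C1C(I)=C[C@@H](C[C@H](O)[C@@H](O[Si](C)(C)C(C)(C)C)[C@]2(C)CCCC(C)(C)[C@H]2CC=O)[C@@H]1CN(C)C | intermediate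
20 | macrocyclic 7,11-diol (7R,11S), C9–OTBS, C16–CH2NMe2 | CN(C)C[C@@H]1C(=O)C2=C[C@H]1C[C@H](O)[C@@H](O[Si](C)(C)C(C)(C)C)[C@]3(C)CCCC(C)(C)[C@H]3C[C@H]2O | intermediate
21 | 7,11-diacetate of 20 | CN(C)C[C@@H]1C(=O)C2=C[C@H]1C[C@H](OC(C)=O)[C@@H](O[Si](C)(C)C(C)(C)C)[C@]3(C)CCCC(C)(C)[C@H]3C[C@H]2OC(C)=O | intermediate
22 | C9 alcohol (desilylated 21) | CN(C)C[C@@H]1C(=O)C2=C[C@H]1C[C@H](OC(C)=O)[C@@H](O)[C@]3(C)CCCC(C)(C)[C@H]3C[C@H]2OC(C)=O | intermediate
23 | C9 ketone, the C17 dimethylamine adduct of the target | CN(C)C[C@@H]1C(=O)C2=C[C@H]1C[C@H](OC(C)=O)C(=O)[C@]3(C)CCCC(C)(C)[C@H]3C[C@H]2OC(C)=O | intermediate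
24 | trimethylammonium iodide of 23 | C[N+](C)(C)C[C@@H]1C(=O)C2=C[C@H]1C[C@H](OC(C)=O)C(=O)[C@]3(C)CCCC(C)(C)[C@H]3C[C@H]2OC(C)=O.[I-] | intermediate
25 | CNP0417044.1, (5R,7R,10R,11S,13R)-7,11-diacetoxy-8,9-seco-ent-kaura-8(14),16-diene-9,15-dione | C=C1C(=O)C2=C[C@H]1C[C@H](OC(C)=O)C(=O)[C@]1(C)CCCC(C)(C)[C@H]1C[C@H]2OC(C)=O | target

**Step count and risks**
Total step count: 19. Longest linear sequence: 19 steps (1 → 25; 13 is bought).

Steps most likely to fail:

1. Step 15 (ring closure at C7–C8). The electron-poor 2-iodoenone may lose iodine by protonation of the metallated enone before it adds across the ring, and the ring may override the ligand at C7. The fallback masks the enone carbonyl so that an ordinary alkenyl iodide is used; it sets out from 18 and comes back at 23. Acetylation of 18 (Ac2O, DMAP) gives the C11 acetate F1. Luche reduction (NaBH4, CeCl3·7H2O) gives the 2-iodocyclopent-2-enol F2 (either C15 epimer serves), which is silylated (TBSOTf, 2,6-lutidine) to the bis-silyl ether F3. Acetal hydrolysis gives the aldehyde F4, and Nozaki–Hiyama–Kishi closure under the step 15 conditions gives the macrocyclic allylic alcohol F5. Acetylation gives the diacetate F6, HF·pyridine removes both silyl groups to give the 9,15-diol F7, and Dess–Martin periodinane oxidises both carbinols at once to 23.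

2. Step 10 (C12–C13 bond and C16 aminomethylation). Fluoride may desilylate or eliminate the acceptor, or proton transfer may quench the enolate before conjugate addition. The fallback swaps the acetal for a Lewis-acid-stable thioacetal and uses Lewis acid activation; it sets out from 10 (isolated after the Me2S work-up) and comes back at 15. Thioacetalisation of the aldehyde (1,3-propanedithiol, BF3·OEt2) gives the dithiane ketone F8. Kinetic silylation (LiN(iPr)2, Me3SiCl) gives the silyl enol ether F9. Me3SiOTf-catalysed Mukaiyama–Michael addition to 13 followed by Eschenmoser's salt gives the dithiane Mannich base F10. PhI(OCOCF3)2 in MeOH (with CF3CO2H to protect the amine) turns the dithiane into the dimethyl acetal, which is 15.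

3. Step 5 (ring A closure). The C4 radical may be reduced before it cyclises (simple hydrogenation of the isopropenyl group), or hydrazide 6 may not fragment cleanly. The fallback forms the same C3–C4 bond by a Giese cyclisation onto a removable ester; it sets out from 2 and comes back at 7. Alkylation of the enolate of 2 with methyl 2-(bromomethyl)acrylate gives the acrylate F11. Fe(acac)3/PhSiH3 in EtOH should effect 6-endo Giese cyclisation of the C4 radical onto the acrylate terminus to give the C2 ester F12. Saponification (LiOH) gives the acid F13, and acridinium photoredox hydrodecarboxylation (9-mesityl-10-methylacridinium tetrafluoroborate, PhSSPh, blue light) or Barton decarboxylation gives 7.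

**Further compounds**
F1 | step 15 | C11 acetate of 18 | O=C1C(I)=C[C@@H](C[C@H](OC(C)=O)[C@@H](O[Si](C)(C)C(C)(C)C)[C@]2(C)CCCC(C)(C)[C@H]2CC(OC)OC)[C@@H]1CN(C)C
F2 | step 15 | 2-iodocyclopent-2-enol from F1 (C15 epimers) | OC1C(I)=C[C@@H](C[C@H](OC(C)=O)[C@@H](O[Si](C)(C)C(C)(C)C)[C@]2(C)CCCC(C)(C)[C@H]2CC(OC)OC)[C@@H]1CN(C)C
F3 | step 15 | C15 tert-butyldimethylsilyl ether of F2 | CC(C)(C)[Si](C)(C)OC1C(I)=C[C@@H](C[C@H](OC(C)=O)[C@@H](O[Si](C)(C)C(C)(C)C)[C@]2(C)CCCC(C)(C)[C@H]2CC(OC)OC)[C@@H]1CN(C)C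
F4 | step 15 | C7 aldehyde of F3 | CC(C)(C)[Si](C)(C)OC1C(I)=C[C@@H](C[C@H](OC(C)=O)[C@@H](O[Si](C)(C)C(C)(C)C)[C@]2(C)CCCC(C)(C)[C@H]2CC=O)[C@@H]1CN(C)C
F5 | step 15 | macrocyclic C7 alcohol with C15–OTBS and C9–OTBS | CN(C)C[C@@H]1C(O[Si](C)(C)C(C)(C)C)C2=C[C@H]1C[C@H](OC(C)=O)[C@@H](O[Si](C)(C)C(C)(C)C)[C@]3(C)CCCC(C)(C)[C@H]3C[C@H]2O
F6 | step 15 | 7,11-diacetate of F5 | CN(C)C[C@@H]1C(O[Si](C)(C)C(C)(C)C)C2=C[C@H]1C[C@H](OC(C)=O)[C@@H](O[Si](C)(C)C(C)(C)C)[C@]3(C)CCCC(C)(C)[C@H]3C[C@H]2OC(C)=O
F7 | step 15 | 9,15-diol from F6 | CN(C)C[C@@H]1C(O)C2=C[C@H]1C[C@H](OC(C)=O)[C@@H](O)[C@]3(C)CCCC(C)(C)[C@H]3C[C@H]2OC(C)=O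
F8 | step 10 | 1,3-dithiane of keto aldehyde 10 | CC(=O)[C@@H](O[Si](C)(C)C(C)(C)C)[C@]1(C)CCCC(C)(C)[C@H]1CC2SCCCS2
F9 | step 10 | trimethylsilyl enol ether of F8 | C=C(O[Si](C)(C)C)[C@@H](O[Si](C)(C)C(C)(C)C)[C@]1(C)CCCC(C)(C)[C@H]1CC2SCCCS2
F10 | step 10 | dithiane analogue of Mannich base 15 | O=C1[C@@H](CN(C)C)[C@H](CC(=O)[C@@H](O[Si](C)(C)C(C)(C)C)[C@]2(C)CCCC(C)(C)[C@H]2CC3SCCCS3)[C@@H](O[Si](C)(C)C(C)(C)C)C1
F11 | step 5 | methyl 2-{[(1R,6R)-1,3-dimethyl-2-oxo-6-(prop-1-en-2-yl)cyclohex-3-en-1-yl]methyl}acrylate | CC1=CC[C@H](C(C)=C)[C@@](C)(CC(=C)C(=O)OC)C1=O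
F12 | step 5 | C2 methyl ester of decalin enone 7 (C2 epimers) | CC1=CC[C@@H]2C(C)(C)CC(C(=O)OC)C[C@@]2(C)C1=O
F13 | step 5 | C2 carboxylic acid of decalin enone 7 | CC1=CC[C@@H]2C(C)(C)CC(C(=O)O)C[C@@]2(C)C1=O
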